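The dihydropyran ring C is cut by a retro-oxa-[4+2] through C4–C3 and O1–C2. The feature exploited is that O1–C8a–C4a–C4 of rings A/C is a latent ortho-quinone methide and the cis C2–C3 pair a latent (Z)-alkene. In the key step a chiral Brønsted acid dehydrates a salicyl alcohol (5-O-galloyl and 7-O-benzyl leave one phenol only). The resulting quinone methide then joins the (Z)-enol gallate of the B-ring arylacetaldehyde. Ring C, both stereocentres and the full skeleton, both gallates included, arise at once. The precursors are two flat, achiral, perbenzylated fragments, and only hydrogenolysis follows.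

Key step: step 6

Assumption: the sense of induction of the chiral acid in step 6 cannot be predicted with certainty; it is to be established on the first run.

Step 1
Reactants: 1 3,4-bis(benzyloxy)benzaldehyde
Product: 2 1,2-bis(benzyloxy)-4-ethynylbenzene
Conditions: Ohira–Bestmann reagent (1.2 equiv), K2CO3 (2 equiv), MeOH/THF, rt
Reagents that add atoms: dimethyl (1-diazo-2-oxopropyl)phosphonate (Ohira–Bestmann reagent), CC(=O)C(=[N+]=[N-])P(=O)(OC)OC
Why: The Seyferth–Gilbert homologation in its Ohira–Bestmann form should turn the non-enolisable aryl aldehyde into the terminal alkyne under mild carbonate conditions that leave the benzyl ethers untouched; no stereocentre is formed.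

Step 2
Reactants: 2 1,2-bis(benzyloxy)-4-ethynylbenzene; 3 3,4,5-tris(benzyloxy)benzoic acid
Product: 4 (Z)-2-[3,4-bis(benzyloxy)phenyl]ethenyl 3,4,5-tris(benzyloxy)benzoate
Conditions: Ru(methallyl)2(dppb) (2 mol %), toluene, 50 °C
Reagents that add atoms: none
Why: The ruthenium-catalysed anti-Markovnikov hydro-acyloxylation of a terminal aryl alkyne runs through a ruthenium vinylidene that the carboxylate attacks at the metal-bound carbon, and it should give the (Z)-enol ester, the alkene geometry that later becomes the 2,3-cis relation.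

Step 3
Reactants: 5 2,4,6-trihydroxybenzaldehyde
Product: 6 4-(benzyloxy)-2,6-dihydroxybenzaldehyde
Conditions: BnBr (1.0 equiv), NaHCO3 (1.1 equiv), KI (cat.), MeCN, 60 °C
Reagents that add atoms: benzyl bromide, BrCc1ccccc1
Why: In this Williamson etherification under weak-base control the 4-OH is the most acidic and the only non-chelated phenol, while the 2- and 6-OH are hydrogen-bonded to the formyl oxygen, so one equivalent of benzyl bromide should alkylate O-4.

Step 4
Reactants: 6 4-(benzyloxy)-2,6-dihydroxybenzaldehyde; 3 3,4,5-tris(benzyloxy)benzoic acid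
Product: 7 5-(benzyloxy)-2-formyl-3-hydroxyphenyl 3,4,5-tris(benzyloxy)benzoate
Conditions: 3 (1.0 equiv), DIC (1.05 equiv), DMAP (10 mol %), CH2Cl2, 0 °C
Reagents that add atoms: none
Why: In this Steglich esterification the two phenols are equivalent, so the first acylation poses no regiochemical question, and the second should be slower because the surviving phenol is locked in a strong hydrogen bond to the formyl group.

Step 5
Reactants: 7 5-(benzyloxy)-2-formyl-3-hydroxyphenyl 3,4,5-tris(benzyloxy)benzoate
Product: 8 5-(benzyloxy)-3-hydroxy-2-(hydroxymethyl)phenyl 3,4,5-tris(benzyloxy)benzoate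
Conditions: NaBH(OAc)3 (1.5 equiv), THF, 0 °C to rt; pH 7 phosphate buffer work-up; used without chromatography
Reagents that add atoms: none
Why: In this hydroxyl-directed aldehyde reduction the triacetoxyborohydride binds the ortho phenol and delivers hydride intramolecularly, and the new benzylic oxygen stays boron-bound rather than becoming a free alkoxide, which should suppress galloyl migration and base-induced quinone methide formation.

Step 6
Reactants: 8 5-(benzyloxy)-3-hydroxy-2-(hydroxymethyl)phenyl 3,4,5-tris(benzyloxy)benzoate; 4 (Z)-2-[3,4-bis(benzyloxy)phenyl]ethenyl 3,4,5-tris(benzyloxy)benzoate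
Product: 10 nona-O-benzyl-(−)-epicatechin 3,5-di-O-gallate, via ortho-quinone methide 9 (not isolated)
Conditions: 4 (2.0 equiv), 3,3'-bis(2,4,6-triisopropylphenyl)-1,1'-binaphthyl-2,2'-diyl N-triflylphosphoramide (10 mol %) as the enantiomer that leads to the (2R,3R) series, 5 Å MS, toluene, −20 °C; 8 added over 10 h by syringe pump
Reagents that add atoms: none
Why: Proposed new method: the acid dehydrates 8 to the hydrogen-bonded ortho-quinone methide 9, C3 of 4 attacks its methylene terminus C4 while the carbonyl oxygen O1 closes on the developing 4-benzyloxybenzylic cation at C2, an asynchronous inverse-electron-demand oxa-[4+2] cycloaddition driven by rearomatisation of ring A. The closest known reaction types are the chiral-phosphoric-acid-catalysed [4+2] cycloadditions of in situ formed ortho-quinone methides with styrenes or vinyl sulfides and the heat- or acid-promoted quinone methide/styrene synthesis of flavans, whereas a β-acyloxystyrene and a terminally unsubstituted quinone methide have not been shown under asymmetric catalysis. Ring C, the only ring closed, forms in the intermolecular [4+2] mode (four atoms O1–C8a–C4a–C4 from 9, two atoms C3–C2 from 4), which in the stepwise limit is a 6-exo-trig capture of the C2 cation by O1. The 2,3-cis relation is controlled by suprafacial addition to the (Z)-alkene, and the absolute 2R,3R configuration by the chiral phosphoramide anion, which holds 9 through its O1–H contact and exposes one alkene face of 4 in its aryl-walled pocket. Regioselectivity needs C3 and not C2 as the nucleophilic carbon, and this is secured because the para-benzyloxyaryl group stabilises charge at C2 far better than an acyloxy group would at C3 (p-alkoxystyrenes polymerise cationically with ease, vinyl esters do not). Site selectivity in ring A is secured by the 5-O-galloyl and 7-O-benzyl groups, which leave one phenol only for quinone methide formation, and self-condensation of 9 is held down by slow addition of 8 to excess 4 at low temperature.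

Step 7
Reactants: 10 nona-O-benzyl-(−)-epicatechin 3,5-di-O-gallate
Product: 11 (−)-epicatechin 3,5-di-O-gallate
Conditions: H2 (1 atm), Pd(OH)2/C, THF/MeOH, rt
Reagents that add atoms: none
Why: Neutral catalytic hydrogenolysis should remove all nine benzyl ethers while the alkyl and aryl gallate esters and the C2–O1 bond persist, and neither stereocentre is touched.

Compound list
1 | 3,4-bis(benzyloxy)benzaldehyde | O=Cc1ccc(OCc2ccccc2)c(OCc2ccccc2)c1 | starting material
2 | 1,2-bis(benzyloxy)-4-ethynylbenzene | C#Cc1ccc(OCc2ccccc2)c(OCc2ccccc2)c1 | intermediate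
3 | 3,4,5-tris(benzyloxy)benzoic acid | O=C(O)c1cc(OCc2ccccc2)c(OCc2ccccc2)c(OCc2ccccc2)c1 | starting material
4 | (Z)-2-[3,4-bis(benzyloxy)phenyl]ethenyl 3,4,5-tris(benzyloxy)benzoate | O=C(O/C=C\c1ccc(OCc2ccccc2)c(OCc2ccccc2)c1)c1cc(OCc2ccccc2)c(OCc2ccccc2)c(OCc2ccccc2)c1 | intermediate
5 | 2,4,6-trihydroxybenzaldehyde | O=Cc1c(O)cc(O)cc1O | starting material
6 | 4-(benzyloxy)-2,6-dihydroxybenzaldehyde | O=Cc1c(O)cc(OCc2ccccc2)cc1O | intermediate
7 | 5-(benzyloxy)-2-formyl-3-hydroxyphenyl 3,4,5-tris(benzyloxy)benzoate | O=Cc1c(O)cc(OCc2ccccc2)cc1OC(=O)c1cc(OCc2ccccc2)c(OCc2ccccc2)c(OCc2ccccc2)c1 | intermediate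
8 | 5-(benzyloxy)-3-hydroxy-2-(hydroxymethyl)phenyl 3,4,5-tris(benzyloxy)benzoate | OCc1c(O)cc(OCc2ccccc2)cc1OC(=O)c1cc(OCc2ccccc2)c(OCc2ccccc2)c(OCc2ccccc2)c1 | intermediate
9 | ortho-quinone methide, 3-(benzyloxy)-6-methylidene-5-oxocyclohexa-1,3-dien-1-yl 3,4,5-tris(benzyloxy)benzoate | C=C1C(=O)C=C(OCc2ccccc2)C=C1OC(=O)c1cc(OCc2ccccc2)c(OCc2ccccc2)c(OCc2ccccc2)c1 | intermediate
10 | nona-O-benzyl-(−)-epicatechin 3,5-di-O-gallate, (2R,3R)-7-(benzyloxy)-2-[3,4-bis(benzyloxy)phenyl]chromane-3,5-diyl bis[3,4,5-tris(benzyloxy)benzoate] | O=C(Oc1cc(OCc3ccccc3)cc2c1C[C@@H](OC(=O)c1cc(OCc3ccccc3)c(OCc3ccccc3)c(OCc3ccccc3)c1)[C@@H](c1ccc(OCc3ccccc3)c(OCc3ccccc3)c1)O2)c1cc(OCc3ccccc3)c(OCc3ccccc3)c(OCc3ccccc3)c1 | intermediate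
11 | (−)-epicatechin 3,5-di-O-gallate, (2R,3R) | O=C(Oc1cc(O)cc2c1C[C@@H](OC(=O)c1cc(O)c(O)c(O)c1)[C@@H](c1ccc(O)c(O)c1)O2)c1cc(O)c(O)c(O)c1 | target

Total step count: 7. Longest linear sequence: 5 steps (steps 3, 4, 5, 6, 7, from 5 to 11).

Steps most likely to fail

Risk 1, step 6. The catalyst may discriminate poorly between the two alkene faces. The alkene geometry may leak through a long-lived C2 cation. Self-condensation of the quinone methide may also outrun the only moderately nucleophilic enol ester.

The fallback uses known chemistry and forms the same two ring-C bonds at the flavylium oxidation level. It sets out from 2, 3 and 7 and comes back to the route at 11.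
- Alkyne 2 and acid 3 are joined by gold-catalysed oxidative acyloxylation (Ph3PAuNTf2, 8-methylquinoline N-oxide, 1,2-dichloroethane) to 2-[3,4-bis(benzyloxy)phenyl]-2-oxoethyl 3,4,5-tris(benzyloxy)benzoate F1.
- F1 and aldehyde 7 are condensed with dry HCl in EtOAc at 0 °C, the classical salicylaldehyde/aryl ketone flavylium condensation, to perbenzylated cyanidin 3,5-di-O-gallate chloride F2.
- Hydrogenation over Pd/C in THF/MeOH should saturate the pyrylium ring from one face (cis) and remove the benzyl groups. This gives racemic material, that is 11 together with (2S,3S)-epicatechin 3,5-di-O-gallate F3.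
- The two enantiomers are separated by preparative HPLC on a chiral polysaccharide phase.

Risk 2, step 5. The galloyl group may migrate from the phenolic oxygen to the new benzylic oxygen. Premature ionisation may also lead to over-reduction to the methyl arene.

The fallback reduces before acylating and locks the salicyl alcohol as a cyclic boronate. It sets out from 6 and comes back to the route at 9, and hence 10.
- 6 is reduced (NaBH4, THF/EtOH, 0 °C) to 5-(benzyloxy)-2-(hydroxymethyl)benzene-1,3-diol F4.
- F4 is condensed at once with PhB(OH)2 (toluene, 4 Å MS) to 7-(benzyloxy)-2-phenyl-4H-1,3,2-benzodioxaborinin-5-ol F5.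
- The remaining phenol is esterified with 3 (DIC, DMAP) to 7-(benzyloxy)-2-phenyl-4H-1,3,2-benzodioxaborinin-5-yl 3,4,5-tris(benzyloxy)benzoate F6.
- F6 should release 9 under the acid of step 6 or on warming.

Risk 3, step 4. Over-acylation to the bis-ester may occur. The activated acid may also be lost as N-acylurea, because chelated phenols are poor nucleophiles.

The fallback replaces kinetic mono-acylation by exhaustive acylation and self-limiting mono-cleavage. It sets out from 6 and comes back to the route at 7.
- 6 is treated with excess 3, DIC and stoichiometric DMAP to give 5-(benzyloxy)-2-formyl-1,3-phenylene bis[3,4,5-tris(benzyloxy)benzoate] F7.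
- One equivalent of NaOMe in THF/MeOH at −40 °C then removes one ester.
- The first-liberated phenoxide is conjugated with the formyl group and should deactivate the remaining ester.

Further compounds
F1 | step 6 | 2-[3,4-bis(benzyloxy)phenyl]-2-oxoethyl 3,4,5-tris(benzyloxy)benzoate | O=C(COC(=O)c1cc(OCc2ccccc2)c(OCc2ccccc2)c(OCc2ccccc2)c1)c1ccc(OCc2ccccc2)c(OCc2ccccc2)c1
F2 | step 6 | perbenzylated cyanidin 3,5-di-O-gallate chloride (flavylium salt) | [Cl-].O=C(Oc1cc(OCc3ccccc3)cc2[o+]c(-c3ccc(OCc4ccccc4)c(OCc4ccccc4)c3)c(OC(=O)c3cc(OCc4ccccc4)c(OCc4ccccc4)c(OCc4ccccc4)c3)cc12)c1cc(OCc3ccccc3)c(OCc3ccccc3)c(OCc3ccccc3)c1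
F3 | step 6 | (2S,3S)-epicatechin 3,5-di-O-gallate | O=C(Oc1cc(O)cc2c1C[C@H](OC(=O)c1cc(O)c(O)c(O)c1)[C@H](c1ccc(O)c(O)c1)O2)c1cc(O)c(O)c(O)c1
F4 | step 5 | 5-(benzyloxy)-2-(hydroxymethyl)benzene-1,3-diol | OCc1c(O)cc(OCc2ccccc2)cc1O
F5 | step 5 | 7-(benzyloxy)-2-phenyl-4H-1,3,2-benzodioxaborinin-5-ol | Oc1cc(OCc2ccccc2)cc2c1COB(c1ccccc1)O2
F6 | step 5 | 7-(benzyloxy)-2-phenyl-4H-1,3,2-benzodioxaborinin-5-yl 3,4,5-tris(benzyloxy)benzoate | O=C(Oc1cc(OCc2ccccc2)cc2c1COB(c1ccccc1)O2)c1cc(OCc2ccccc2)c(OCc2ccccc2)c(OCc2ccccc2)c1
F7 | step 4 | 5-(benzyloxy)-2-formyl-1,3-phenylene bis[3,4,5-tris(benzyloxy)benzoate] | O=Cc1c(OC(=O)c2cc(OCc3ccccc3)c(OCc3ccccc3)c(OCc3ccccc3)c2)cc(OCc2ccccc2)cc1OC(=O)c1cc(OCc2ccccc2)c(OCc2ccccc2)c(OCc2ccccc2)c1
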